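The depside C–O ester bond is cut last; the route then rests on making ring A from two open-chain three-carbon units. One TiCl4-mediated formal (3+3) cyclocondensation forms the C3–C4 and C1–C6 bonds of ring A and aromatizes it: C1 with its carboxyl carbon, C2–OH and C3–Cl come from a bis(silyloxy)diene made from methyl 4-chloroacetoacetate, and C4–OMe, C5–H and C6–propyl from 1,1-dimethoxyhex-1-en-3-one. The step exploits that C3–Cl lies between the oxygen-bearing C2 and C4, a site that electrophilic chlorination of a preformed resorcylate reaches poorly. Ring B comes from 5-propylresorcinol as its benzyl 2,4-dihydroxy-6-propylbenzoate.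

Key step: step 5

Remark on the chemistry: the target has no stereocentre; 2, 3, 4, 9 and 11 are expected as mixtures of double-bond isomers and 12 as a mixture of diastereomers, so their SMILES carry no stereodescriptors; this is immaterial because these centres end up in the aromatic ring A or in the symmetric acetal carbon of 10.

Step 1
Reactants: 1 methyl 4-chloroacetoacetate
Product: 2 methyl 4-chloro-3-(trimethylsilyloxy)but-2-enoate
Conditions: Me3SiCl, Et3N, toluene, 20 °C; filtration under argon, distillation at reduced pressure
Reagents that add atoms: chlorotrimethylsilane, C[Si](C)(C)Cl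
Why: Silyl enol ether formation by soft enolization, in which Et3N removes the acidic C2 proton of the β-keto ester and Me3SiCl traps the ketone enolate on oxygen, while the non-polar solvent precipitates the ammonium chloride and keeps N-alkylation at the CH2Cl group slow.

Step 2
Reactants: 2 methyl 4-chloro-3-(trimethylsilyloxy)but-2-enoate
Product: 4 4-chloro-1-methoxy-1,3-bis(trimethylsilyloxy)buta-1,3-diene, via lithium 4-chloro-1-methoxy-3-(trimethylsilyloxy)buta-1,3-dien-1-olate 3 (not isolated)
Conditions: LiN(iPr)2, THF, −78 °C; then Me3SiCl, −78 to 20 °C; evaporation, pentane, filtration under argon, used crude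
Reagents that add atoms: chlorotrimethylsilane, C[Si](C)(C)Cl
Why: Kinetic γ-deprotonation of the β-silyloxy enoate at the CH2Cl group by LiN(iPr)2 gives the extended dienolate 3, whose O-silylation on the ester oxygen (silyl ketene acetal formation) gives the bis(silyloxy)diene, the low temperature preventing chloride loss from the chlorinated terminus.

Step 3
Reactants: 5 butanoyl chloride; 6 1,1-dichloroethene
Product: 8 1,1-dichlorohex-1-en-3-one, via 1,1,1-trichlorohexan-3-one 7 (not isolated)
Conditions: AlCl3, CH2Cl2, 0 to 20 °C; ice and dilute aqueous HCl; distillation at reduced pressure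
Reagents that add atoms: none
Why: Friedel–Crafts-type acylation of an alkene (Kondakov acylation), in which the AlCl3-activated acyl chloride adds to the CH2 terminus of 6, chloride capture gives trichloro ketone 7, and loss of HCl across the acidic α-CH2 on distillation gives the conjugated dichlorovinyl ketone.

Step 4
Reactants: 8 1,1-dichlorohex-1-en-3-one
Product: 10 1,1-dimethoxyhex-1-en-3-one, via 1-chloro-1-methoxyhex-1-en-3-one 9 (not isolated)
Conditions: NaOMe (two equivalents), MeOH, 0 to 20 °C; Et2O, filtration, bulb-to-bulb distillation
Reagents that add atoms: sodium methoxide, [Na+].[O-]C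
Why: Two consecutive conjugate addition–elimination (vinylic substitution) steps replace both β-chlorides by methoxide, and the resulting push–pull ketene acetal is a much poorer acceptor, so two equivalents of NaOMe should stop at 10.

Step 5
Reactants: 4 4-chloro-1-methoxy-1,3-bis(trimethylsilyloxy)buta-1,3-diene; 10 1,1-dimethoxyhex-1-en-3-one
Product: 13 methyl 3-chloro-2-hydroxy-4-methoxy-6-propylbenzoate, via methyl 4-chloro-5-methoxy-3,7-dioxodec-5-enoate 11 (not isolated), via methyl 3-chloro-6-hydroxy-4-methoxy-2-oxo-6-propylcyclohex-4-ene-1-carboxylate 12 (not isolated)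
Conditions: TiCl4 (one equivalent), 4 Å molecular sieves, CH2Cl2, −78 to 20 °C; dilute aqueous HCl; chromatography
Reagents that add atoms: none
Why: TiCl4 binds the carbonyl of 10 and makes its acetal carbon a dialkoxycarbenium-like centre, to which the chlorinated terminus of diene 4 adds (vinylogous Mukaiyama–Michael addition); loss of methoxide to titanium then gives the β-methoxy enone 11 and the C3–C4 bond. The remaining nucleophilic carbon, between ester and ketone, attacks the TiCl4-activated propyl ketone in an intramolecular Mukaiyama aldol addition, a 6-exo-trig (enolexo) closure that forms C1–C6 and gives 12, the only ring closed. Loss of water across C1–C6 and enolization of the C2 ketone aromatize 12 to 13, so no stereocentre survives. The closest known reaction type is the TiCl4-mediated formal (3+3) cyclocondensation of 1,3-bis(silyloxy)-1,3-dienes, 4-substituted ones included, with masked 1,3-dicarbonyl dielectrophiles (3-oxo acetals, 3-oxo orthoesters, ketene acetal or dithioacetal enones) to give salicylates. The step needs regioselective pairing of the two ends: the more nucleophilic diene terminus must take the acetal carbon and not the ketone, which the vinylogous-carbonate character of 10 should secure because its carbonyl is deactivated towards 1,2-addition while its β-carbon carries the positive charge; the reversed pairing would give the 6-methoxy-4-propyl isomer. Because chlorine is fixed on the diene terminus it can only end between C2–OH and C4–OMe, and the methoxy group that is kept is already the 4-O-methyl ether.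

Step 6
Reactants: 13 methyl 3-chloro-2-hydroxy-4-methoxy-6-propylbenzoate
Product: 14 3-chloro-2-hydroxy-4-methoxy-6-propylbenzoic acid
Conditions: KOH (excess), aqueous DMSO, 90 °C; then ice, dilute aqueous HCl to pH 2
Reagents that add atoms: potassium hydroxide, [K+].[OH-]
Why: Saponification of the hindered, chelated salicylate by the poorly solvated hydroxide of aqueous DMSO, with the aryl chloride and aryl methyl ether inert to hydroxide and cold acidification avoiding decarboxylation of the electron-rich acid.

Step 7
Reactants: 15 5-propylresorcinol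
Product: 16 2,4-dihydroxy-6-propylbenzoic acid
Conditions: MeOMgOCO2Me (excess, solution in DMF), DMF, 120–130 °C, N2; then ice-cold aqueous HCl; extraction into aqueous NaHCO3 and reacidification
Reagents that add atoms: methyl magnesium carbonate MeOMgOCO2Me, [Mg+2].C[O-].COC(=O)[O-]
Why: Kolbe–Schmitt-type carboxylation driven by formation of the magnesium-chelated salicylate, in which attack at C4 (equivalent to C6), ortho to one hydroxyl and para to the other, is expected to prevail over the position between the two hydroxyls.

Step 8
Reactants: 16 2,4-dihydroxy-6-propylbenzoic acid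
Product: 18 benzyl 2,4-dihydroxy-6-propylbenzoate, via potassium 2,4-dihydroxy-6-propylbenzoate 17 (not isolated)
Conditions: KHCO3, benzyl bromide, DMF, 20 to 40 °C
Reagents that add atoms: benzyl bromide, BrCc1ccccc1
Why: Chemoselective SN2 alkylation of the carboxylate, since KHCO3 deprotonates only the carboxylic acid and leaves both phenols protonated and unreactive towards benzyl bromide.

Step 9
Reactants: 14 3-chloro-2-hydroxy-4-methoxy-6-propylbenzoic acid; 18 benzyl 2,4-dihydroxy-6-propylbenzoate
Product: 20 benzyl 4-[(3-chloro-2-hydroxy-4-methoxy-6-propylbenzoyl)oxy]-2-hydroxy-6-propylbenzoate, via 3-chloro-2-hydroxy-4-methoxy-6-propylbenzoic trifluoroacetic anhydride 19 (not isolated)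
Conditions: (CF3CO)2O (excess), toluene, 20 °C; evaporation, aqueous NaHCO3 wash, chromatography
Reagents that add atoms: none
Why: Esterification through the mixed trifluoroacetic anhydride, whose ionization to an aroylium-type acylating species overcomes the 2,6-disubstitution of ring A, while the 4-hydroxyl of 18 is the only phenol not locked in a hydrogen bond to an ortho carbonyl and is therefore the expected site of acylation.

Step 10
Reactants: 20 benzyl 4-[(3-chloro-2-hydroxy-4-methoxy-6-propylbenzoyl)oxy]-2-hydroxy-6-propylbenzoate
Product: 21 3-chlorodivaricatic acid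
Conditions: H2 (1 atm, uptake stopped at one equivalent), 10% Pd/C, EtOAc, 20 °C, no base
Reagents that add atoms: none
Why: Hydrogenolysis of the benzylic C–O bond over Pd/C is much faster than hydrodechlorination of an electron-rich aryl chloride in a neutral, base-free medium, so limiting H2 to one equivalent should free the acid with the chloride and the depside ester intact.

Compound list
1 | methyl 4-chloroacetoacetate (methyl 4-chloro-3-oxobutanoate) | COC(=O)CC(=O)CCl | starting material
2 | methyl 4-chloro-3-(trimethylsilyloxy)but-2-enoate | COC(=O)C=C(CCl)O[Si](C)(C)C | intermediate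
3 | lithium 4-chloro-1-methoxy-3-(trimethylsilyloxy)buta-1,3-dien-1-olate (not isolated) | [Li+].COC([O-])=CC(=CCl)O[Si](C)(C)C | intermediate
4 | 4-chloro-1-methoxy-1,3-bis(trimethylsilyloxy)buta-1,3-diene | COC(O[Si](C)(C)C)=CC(=CCl)O[Si](C)(C)C | intermediate
5 | butanoyl chloride | CCCC(Cl)=O | starting material
6 | 1,1-dichloroethene | C=C(Cl)Cl | starting material
7 | 1,1,1-trichlorohexan-3-one (not isolated) | CCCC(=O)CC(Cl)(Cl)Cl | intermediate
8 | 1,1-dichlorohex-1-en-3-one | CCCC(=O)C=C(Cl)Cl | intermediate
9 | 1-chloro-1-methoxyhex-1-en-3-one (not isolated) | CCCC(=O)C=C(Cl)OC | intermediate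
10 | 1,1-dimethoxyhex-1-en-3-one | CCCC(=O)C=C(OC)OC | intermediate
11 | methyl 4-chloro-5-methoxy-3,7-dioxodec-5-enoate (not isolated; present as its titanium or silyl enolate) | COC(=O)CC(=O)C(Cl)C(OC)=CC(=O)CCC | intermediate
12 | methyl 3-chloro-6-hydroxy-4-methoxy-2-oxo-6-propylcyclohex-4-ene-1-carboxylate (not isolated) | COC(=O)C1C(=O)C(Cl)C(OC)=CC1(O)CCC | intermediate
13 | methyl 3-chloro-2-hydroxy-4-methoxy-6-propylbenzoate | CCCc1cc(OC)c(Cl)c(O)c1C(=O)OC | intermediate
14 | 3-chloro-2-hydroxy-4-methoxy-6-propylbenzoic acid | CCCc1cc(OC)c(Cl)c(O)c1C(=O)O | intermediate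
15 | 5-propylresorcinol (5-propylbenzene-1,3-diol) | CCCc1cc(O)cc(O)c1 | starting material
16 | 2,4-dihydroxy-6-propylbenzoic acid | CCCc1cc(O)cc(O)c1C(=O)O | intermediate
17 | potassium 2,4-dihydroxy-6-propylbenzoate (not isolated) | [K+].CCCc1cc(O)cc(O)c1C([O-])=O | intermediate
18 | benzyl 2,4-dihydroxy-6-propylbenzoate | CCCc1cc(O)cc(O)c1C(=O)OCc1ccccc1 | intermediate
19 | 3-chloro-2-hydroxy-4-methoxy-6-propylbenzoic trifluoroacetic anhydride (not isolated) | CCCc1cc(OC)c(Cl)c(O)c1C(=O)OC(=O)C(F)(F)F | intermediate
20 | benzyl 4-[(3-chloro-2-hydroxy-4-methoxy-6-propylbenzoyl)oxy]-2-hydroxy-6-propylbenzoate | CCCc1cc(OC(=O)c2c(CCC)cc(OC)c(Cl)c2O)cc(O)c1C(=O)OCc1ccccc1 | intermediate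
21 | 3-chlorodivaricatic acid, 4-[(3-chloro-2-hydroxy-4-methoxy-6-propylbenzoyl)oxy]-2-hydroxy-6-propylbenzoic acid | CCCc1cc(OC(=O)c2c(CCC)cc(OC)c(Cl)c2O)cc(O)c1C(=O)O | target

Total step count: 10 steps.
Longest linear sequence: 6 steps (steps 1, 2, 5, 6, 9, 10; the enone branch through steps 3, 4, 5, 6, 9, 10 is equally long; ring B joins after steps 7 and 8).

Steps most likely to fail

Step 5. The first C–C bond formation may be slow because the chlorinated diene terminus is hindered and less nucleophilic. Desilylation of 4 or 1,2-attack at the ketone could then compete and erode the regioselectivity. The fallback introduces chlorine by halogenating a saturated 1,3-diketone instead of by ring construction, and sets out from 15. Hydrogenation of 15 as its monosodium salt (H2, Pd/C, one equivalent of aqueous NaOH) should stop at 5-propylcyclohexane-1,3-dione F1. Two equivalents of SO2Cl2 in CH2Cl2 chlorinate the doubly activated C2 to give 2,2-dichloro-5-propylcyclohexane-1,3-dione F2. HCl in DMF at about 100 °C (chlorine shift, then dehydrochlorination and enolization) aromatizes F2 to 2-chloro-5-propylbenzene-1,3-diol F3, with chlorine fixed between the two hydroxyls. Carboxylation of F3 with MeOMgOCO2Me in hot DMF, where both open ring positions are equivalent, gives 3-chloro-2,4-dihydroxy-6-propylbenzoic acid F4. MeI and K2CO3 in acetone then methylate the carboxyl group and the non-chelated 4-hydroxyl, and the route is rejoined at 13.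

Step 9. Acyl transfer from the hindered mixed anhydride may be slow, so self-acylation through the free 2-hydroxyl of ring A or acylation at the wrong phenol could compete. The fallback masks that hydroxyl and couples with a carbodiimide, setting out from 13. Benzyl bromide and K2CO3 in DMF give methyl 2-(benzyloxy)-3-chloro-4-methoxy-6-propylbenzoate F5. KOH in aqueous DMSO gives 2-(benzyloxy)-3-chloro-4-methoxy-6-propylbenzoic acid F6. Steglich esterification of F6 with 18 (N,N'-dicyclohexylcarbodiimide, 4-(dimethylamino)pyridine, CH2Cl2) gives benzyl 4-{[2-(benzyloxy)-3-chloro-4-methoxy-6-propylbenzoyl]oxy}-2-hydroxy-6-propylbenzoate F7. Hydrogenolysis with two equivalents of H2 over Pd/C in EtOAc removes both benzyl groups and comes back at 21.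

Step 10. Hydrodechlorination of ring A may compete with debenzylation, or debenzylation may be incomplete when the H2 uptake is cut short. The fallback avoids hydrogen altogether and sets out from 16. Allyl bromide and KHCO3 in DMF give prop-2-enyl 2,4-dihydroxy-6-propylbenzoate F8. Coupling of F8 with 14 by (CF3CO)2O in toluene gives prop-2-enyl 4-[(3-chloro-2-hydroxy-4-methoxy-6-propylbenzoyl)oxy]-2-hydroxy-6-propylbenzoate F9. Catalytic Pd(PPh3)4 (zerovalent palladium) with PhSiH3 in CH2Cl2 at 20 °C removes the allyl group as propene under non-basic conditions that leave the aryl chloride and the depside ester alone, and comes back at 21.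

Further compounds
F1 | step 5 | 5-propylcyclohexane-1,3-dione | CCCC1CC(=O)CC(=O)C1
F2 | step 5 | 2,2-dichloro-5-propylcyclohexane-1,3-dione | CCCC1CC(=O)C(Cl)(Cl)C(=O)C1
F3 | step 5 | 2-chloro-5-propylbenzene-1,3-diol | CCCc1cc(O)c(Cl)c(O)c1
F4 | step 5 | 3-chloro-2,4-dihydroxy-6-propylbenzoic acid | CCCc1cc(O)c(Cl)c(O)c1C(=O)O
F5 | step 9 | methyl 2-(benzyloxy)-3-chloro-4-methoxy-6-propylbenzoate | CCCc1cc(OC)c(Cl)c(OCc2ccccc2)c1C(=O)OC
F6 | step 9 | 2-(benzyloxy)-3-chloro-4-methoxy-6-propylbenzoic acid | CCCc1cc(OC)c(Cl)c(OCc2ccccc2)c1C(=O)O
F7 | step 9 | benzyl 4-{[2-(benzyloxy)-3-chloro-4-methoxy-6-propylbenzoyl]oxy}-2-hydroxy-6-propylbenzoate | CCCc1cc(OC(=O)c2c(CCC)cc(OC)c(Cl)c2OCc2ccccc2)cc(O)c1C(=O)OCc1ccccc1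
F8 | step 10 | prop-2-enyl 2,4-dihydroxy-6-propylbenzoate | CCCc1cc(O)cc(O)c1C(=O)OCC=C
F9 | step 10 | prop-2-enyl 4-[(3-chloro-2-hydroxy-4-methoxy-6-propylbenzoyl)oxy]-2-hydroxy-6-propylbenzoate | CCCc1cc(OC(=O)c2c(CCC)cc(OC)c(Cl)c2O)cc(O)c1C(=O)OCC=C
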